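**The problem**

Numbering used throughout: ring C1 (ketone), C2 (methyl-bearing epoxide carbon), C3 (epoxide CH), C4 (CH2), C5 (side-chain carbon), C6 (angelate carbon); side chain C7 (carrying the exocyclic methylene C14), C8 (acetate carbinol), C9–C11 (prenyl end).

The target is a single cyclohexanone ring that carries an α,β-epoxide, an α'-angelate and, at C5, a branched chain with a 1,1-disubstituted alkene, an allylic acetate and a prenyl terminus. It has five stereocentres: the C5 chain and the C6 ester are trans, the C2–C3 epoxide lies on the face of the C5 chain, and C8 sits outside the ring. The trans C5/C6 pair fixes a half-chair with both groups equatorial, so hydride should add axially to a C1 ketone, and the resulting C1 carbinol can steer an epoxidant to the correct face of C2=C3. C5 and C6 can therefore control C2 and C3, whereas C8 is insulated by the sp2 carbon C7 and needs its own control. Several groups are fragile: the angelate isomerises to the tiglate under nucleophilic or basic acylation, C6–H is α to a ketone and bears an acyloxy group, the epoxy ketone tolerates neither strong acid nor base, and the prenyl alkene rules out peracids. The oxidised ring functions must therefore come late and by directed or chemoselective reagents. The enabling feature is that, with C7 at the carboxyl level, a C2=C3 alkene is γ,δ to that carbonyl and C5 is its α-carbon. Tying C7 through oxygen to C2 gives a six-membered lactone whose ketene acetal can form the C4–C5 bond, the carbocycle and the C5 centre in one [3,3] shift.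

**Retrosynthesis**

Epoxide C–O bonds. Target 33 is taken back to epoxy alcohol 32 and then to allylic alcohol 31 by removing both epoxide C–O bonds. Direct nucleophilic epoxidation of enone 30 is rejected: in 2-methyl-5-substituted cyclohexenones (carvone is the model) peroxide anion enters anti to the C5 group, which is the wrong face, and the alkaline medium endangers the angelate and C6. Peracids are excluded by the prenyl alkene. A C1 hydroxyl on the face of the C5 chain makes C2=C3 the only alkene with a free allylic hydroxyl. The forward steps must deliver hydride to 30 from the face of the ester and oxygen syn to the new hydroxyl.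

Angelate C–O bond and the two ring oxygens. Enone 30 is cut at the ester to hydroxy enone 27 and angelic acid 28. Hydroxy enone 27 comes from cis-diol 26, and 26 from acetonide 25. Acylating one hydroxyl of 26 selectively would be unreliable, but MnO2 distinguishes the allylic C1 carbinol from the C6 carbinol by oxidation. The acylation must be mild and free of nucleophilic catalysts so that the Z geometry survives.

Side-chain functions. Acetate 25 goes back through alcohol 24 and silyl ether 23 to silyloxy ketone 22, hydroxy ketone 21 and ketone 19. The cuts are the acetate C–O bond, the C7=C14 bond and the C8–O bond. A C7 ketone is the natural product of a carboxyl at C7, it activates C8 for oxygenation, and it is the precursor of the methylene. The neighbouring options are weaker: a C7 alkenyl metal would need an unstable β,γ-unsaturated aldehyde, and allylic oxidation of a methylene compound would be unselective. The forward steps need enolisation at the C8 methylene and not at C5, reagent control of the C8 face, and a non-basic methylenation.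

C7–C8 bond. Ketone 19 is cut to Weinreb amide 16 and 5-bromo-2-methylpent-2-ene 17 (as its Grignard reagent 18). Amide 16 comes from acid 14. This removes five carbons and leaves a bicyclic acid with three stereocentres.

C4–C5 bond (key). Acid 14 is the [3,3] product of the silyl ketene acetal 12 of vinyl lactone 11. The retro-step re-forms the lactone O–C2 bond and breaks C4–C5. Against a Diels–Alder or metathesis construction of the same cyclohexene, this cut turns a tertiary C–O centre (C2) stereospecifically into C5, and its precursor maps atom for atom onto a deoxypentose. The forward reaction needs enolate O-silylation to be faster than loss of the C6 oxygen, and a boat transition state.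

C2–vinyl bond and lactone C–O bond. Lactone 11 is cut to methyl ketone 8 and vinylmagnesium bromide 9. The tertiary alkoxide 10 closes onto the ester. Chelation between the ketone and the C1 dioxolane oxygen must place the vinyl group cis to that oxygen.

Back to the sugar. Ketone 8 comes from aldehyde 5 and methylmagnesium bromide 6 via alcohol 7, and 5 from hydroxy ester 4, lactone 3, lactol acetonide 2 and 2-deoxy-D-ribose 1. The sugar's C3 and C4 become C6 and C1, its C2 is C5, C1 is C7 and C5 becomes C2. Only protection and changes of oxidation level are needed.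

**Roads not taken**

Alternative 1: The cut is C5–C6, opening the ring to the acyclic (3Z,6Z)-trienal A1 with the C1 oxygen as a 4-methoxybenzyl ether and the C8 oxygen silylated.
- Forward step: an alkylaluminium chloride Lewis acid would activate the C6 aldehyde, C5 would attack it while a C14 hydrogen passes to oxygen, and cyclohexenol A2 would form.
- Merits: this carbonyl-ene closure makes the ring, the C7=C14 methylene and the C5 and C6 centres at once. It leaves the C6 hydroxyl free for the angelate and the C1 oxygen already on the face needed for directed epoxidation. No hydroxylation, methylenation or C1 redox detour follows, so its endgame is clearly shorter than the chosen one.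
- Weak points: A1 needs two Z-trisubstituted alkenes and two remote stereocentres, each from its own asymmetric step. Its α-alkoxy aldehyde is prone to epimerisation. The trans C5/C6 outcome rests on a chair preference that chelation between the aldehyde and ether oxygens can erode. Hydrogen transfer from C8, or cationic closure onto the prenyl alkene, can compete.
- Comparison: the chosen plan accepts a longer endgame in exchange for ring stereocentres that do not depend on a conformational preference, since C6 is bought and C5 is transferred.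

Alternative 2: The cuts are C1–C2 and C3–C4; the ring is assembled from cyclobutanone A3 (C1, C4, C5, C6 with the silyloxy and ketal groups trans) and 1-(trimethylsilyl)propyne A4.
- Forward step: a zerovalent nickel catalyst with a trialkylphosphine would couple the carbonyl with the alkyne, cleave C1–C4 by β-carbon elimination and close C3–C4 to give cyclohexenone A5.
- Merits: the ring arrives at the enone oxidation level with the C2 methyl in place, in a catalytic and atom-economical step. In oxidation-level economy it is better than the chosen plan, which must remove an acetonide and oxidise C1.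
- Weak points: an enantioenriched trans-2-silyloxy-3-substituted cyclobutanone is itself a multistep target. The α-oxygenated C1–C6 bond can compete in the cleavage, and the silyloxy group invites β-oxygen elimination. The silyl group at C3 must be removed afterwards. The whole C8–C11 chain, the C8 oxygen and C14 still have to be built next to a reactive enone.
- Comparison: the chosen plan offers a rearrangement on an established substrate class, a pool starting material, and a ring that stays robust (acetonide, isolated alkene) while the side chain is built.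

Alternative 3: The cut is the C2=C3 double bond, leading to acyclic tetraene A6 with an isopropenyl group on C1 and an allyl group on C5.
- Forward step: a ruthenium carbene catalyst of the second generation would join these two termini to give cyclohexenol A7.
- Merits: this ring closure is more dependable and milder than a boat Claisen rearrangement of an enolisable β-alkoxy lactone. A7 already carries the C1 hydroxyl cis to the C5 chain and the finished side chain, so the endgame is shorter. In both respects this road is better.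
- Weak points: four sp3 centres (C1, C6, C5, C8), three of them contiguous, must be set in an open chain by several separate asymmetric C–C bond formations with three differentiated oxygens. The prenyl and C7=C14 alkenes can leak into metathesis.
- Comparison: the chosen plan buys two ring centres from a sugar and obtains the third by chirality transfer, so only C8 needs an external chiral reagent. It pays for this with about ten functional-group steps after the ring is formed.

Key step: step 8

Remark on descriptors: several CIP labels change along the route only because neighbouring groups change rank (the dioxolane carbon next to C2 in 4–11, C5 between 22 and 23, C1 and C2 between 31, 32 and 33). The only centre that is actually inverted is C1 (steps 17 and 19). Commercial solutions of LiN(iPr)2, KN(SiMe3)2, MeMgBr and CH2=CHMgBr are assumed.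

**Steps**

Step 1
Reactants: 1 2-deoxy-D-ribose
Product: 2 2-deoxy-3,4-O-isopropylidene-D-erythro-pentopyranose (anomeric mixture)
Conditions: 2-methoxypropene, PPTS (cat.), EtOAc, 0 → 23 °C
Reagents that add atoms: 2-methoxypropene (COC(C)=C)
Why: Kinetic acetal formation on the cis-3,4-diol of the pyranose form under mild acid (acetonide protection); no stereocentre is touched.

Step 2
Reactants: 2 2-deoxy-3,4-O-isopropylidene-D-erythro-pentopyranose
Product: 3 2-deoxy-3,4-O-isopropylidene-D-erythro-pentono-1,5-lactone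
Conditions: TEMPO (cat.), PhI(OAc)2, CH2Cl2, 23 °C
Reagents that add atoms: none
Why: Oxoammonium-mediated oxidation of a lactol to the lactone; the conditions are neutral enough for the acetonide.

Step 3
Reactants: 3 2-deoxy-3,4-O-isopropylidene-D-erythro-pentono-1,5-lactone
Product: 4 methyl 2-[(4S,5R)-5-(hydroxymethyl)-2,2-dimethyl-1,3-dioxolan-4-yl]acetate
Conditions: K2CO3 (0.1 equiv), MeOH, 0 °C; filtered through silica and used at once
Reagents that add atoms: methanol (CO)
Why: Base-catalysed methanolysis (transesterification) of the δ-lactone frees the primary hydroxyl; a weak base at 0 °C should not trigger β-elimination of the dioxolane oxygen, and immediate use forestalls relactonisation.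

Step 4
Reactants: 4 methyl 2-[(4S,5R)-5-(hydroxymethyl)-2,2-dimethyl-1,3-dioxolan-4-yl]acetate
Product: 5 methyl 2-[(4S,5S)-5-formyl-2,2-dimethyl-1,3-dioxolan-4-yl]acetate
Conditions: Dess–Martin periodinane, CH2Cl2, 0 → 23 °C
Reagents that add atoms: none
Why: Dess–Martin oxidation of a primary alcohol; the absence of base keeps the cis α-alkoxy aldehyde from epimerising.

Step 5
Reactants: 5 methyl 2-[(4S,5S)-5-formyl-2,2-dimethyl-1,3-dioxolan-4-yl]acetate; 6 methylmagnesium bromide
Product: 7 methyl 2-[(4S,5R)-5-(1-hydroxyethyl)-2,2-dimethyl-1,3-dioxolan-4-yl]acetate (carbinol epimers)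
Conditions: MeMgBr, THF, −78 °C; aq. NH4Cl at −78 °C
Reagents that add atoms: none
Why: Grignard addition to the aldehyde, far faster than to the methyl ester at −78 °C; the new carbinol centre is oxidised in the next step, and the cold quench prevents the alkoxide from lactonising.

Step 6
Reactants: 7 methyl 2-[(4S,5R)-5-(1-hydroxyethyl)-2,2-dimethyl-1,3-dioxolan-4-yl]acetate
Product: 8 methyl 2-[(4S,5S)-5-acetyl-2,2-dimethyl-1,3-dioxolan-4-yl]acetate
Conditions: Dess–Martin periodinane, CH2Cl2, 0 → 23 °C
Reagents that add atoms: none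
Why: Dess–Martin oxidation of the secondary alcohol converges both epimers on the methyl ketone without base.

Step 7
Reactants: 8 methyl 2-[(4S,5S)-5-acetyl-2,2-dimethyl-1,3-dioxolan-4-yl]acetate; 9 vinylmagnesium bromide
Product: 11 (3aS,4S,7aS)-4-ethenyl-2,2,4-trimethyltetrahydro-4H-[1,3]dioxolo[4,5-c]pyran-6-one, via bromomagnesium alkoxide 10 (not isolated)
Conditions: MgBr2·OEt2, CH2Cl2, −78 °C; CH2=CHMgBr (THF), −78 → 23 °C; aq. NH4Cl
Reagents that add atoms: none
Why: Cram-chelate Grignard addition: magnesium bridges the ketone oxygen and the adjacent dioxolane oxygen, and the vinyl group enters from the face of C1–H, giving the S carbinol with vinyl cis to the dioxolane oxygens. On warming, alkoxide 10 acylates itself on the methyl ester (lactonisation); any uncyclised hydroxy ester should close with a trace of base.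

Step 8
Reactants: 11 (3aS,4S,7aS)-4-ethenyl-2,2,4-trimethyltetrahydro-4H-[1,3]dioxolo[4,5-c]pyran-6-one
Product: 14 (3aS,4R,7aR)-2,2,7-trimethyl-3a,4,5,7a-tetrahydro-1,3-benzodioxole-4-carboxylic acid, via silyl ketene acetal 12 (not isolated), via trimethylsilyl ester 13 (not isolated)
Conditions: Me3SiCl, Et3N, THF, −78 °C, LiN(iPr)2 added dropwise; → 23 °C; then toluene, 100 °C; aq. citric acid work-up
Reagents that add atoms: none
Why: Deprotonation of the only acidic position (C5–H2) in the presence of Me3SiCl gives O-silyl ketene acetal 12 before the lithium enolate can expel the C6 oxygen; on heating, the C5=C7(OSi)–O–C2–C3=C4 array undergoes a concerted suprafacial [3,3] shift that forms C4–C5, breaks O–C2 and leaves silyl ester 13, which is hydrolysed to 14 on work-up. The closest known reaction type is the Ireland–Claisen ring contraction of alkenyl lactone silyl ketene acetals (alicyclic Claisen), in which 6-vinyl six-membered lactones give cyclohex-3-enecarboxylic acids. Because the lactone ring spans the allyl vinyl ether, the transition state is a boat of bicyclo[2.2.2]octane shape; the carbocycle closes at C4 in a formally 6-endo-trig sense, and the new C2=C3 bond is necessarily cis within the ring. The new C5 centre is dictated by C2: the vinyl group reaches only the ketene acetal face on which it stands, which is the face of the dioxolane oxygens, so C7 emerges trans to the C6 oxygen. The step needs O-silylation to outrun β-elimination and C-silylation; the internal quench at −78 °C, and a cis-fused dioxolane that keeps the C6–O bond out of anti-periplanar alignment with the enolate, should secure this. It also needs an axial vinyl group, which the fully substituted C2 can supply because one of its two carbon substituents must be axial in any conformer.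

Step 9
Reactants: 14 (3aS,4R,7aR)-2,2,7-trimethyl-3a,4,5,7a-tetrahydro-1,3-benzodioxole-4-carboxylic acid
Product: 16 (3aS,4R,7aR)-N-methoxy-N,2,2,7-tetramethyl-3a,4,5,7a-tetrahydro-1,3-benzodioxole-4-carboxamide, via acyl imidazole 15 (not isolated)
Conditions: 1,1'-carbonyldiimidazole, CH2Cl2, 0 → 23 °C; MeNH(OMe)·HCl, 23 °C
Reagents that add atoms: N,O-dimethylhydroxylamine hydrochloride (CNOC.Cl)
Why: Weinreb amide formation through the acyl imidazole; near-neutral conditions should leave the C5 centre (α to the carbonyl, β to oxygen) intact.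

Step 10
Reactants: 16 (3aS,4R,7aR)-N-methoxy-N,2,2,7-tetramethyl-3a,4,5,7a-tetrahydro-1,3-benzodioxole-4-carboxamide; 17 5-bromo-2-methylpent-2-ene
Product: 19 5-methyl-1-[(3aS,4R,7aR)-2,2,7-trimethyl-3a,4,5,7a-tetrahydro-1,3-benzodioxol-4-yl]hex-4-en-1-one, via Grignard reagent 18 (not isolated)
Conditions: 17, Mg, THF, 23 → 40 °C; then 16, THF, 0 °C; aq. NH4Cl
Reagents that add atoms: none
Why: Grignard addition to a Weinreb amide; the chelated tetrahedral adduct prevents over-addition and releases the ketone only on work-up.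

Step 11
Reactants: 19 5-methyl-1-[(3aS,4R,7aR)-2,2,7-trimethyl-3a,4,5,7a-tetrahydro-1,3-benzodioxol-4-yl]hex-4-en-1-one
Product: 21 (2S)-2-hydroxy-5-methyl-1-[(3aS,4R,7aR)-2,2,7-trimethyl-3a,4,5,7a-tetrahydro-1,3-benzodioxol-4-yl]hex-4-en-1-one, via potassium enolate 20 (not isolated)
Conditions: KN(SiMe3)2, THF, −78 °C; the enantiomer of (camphorsulfonyl)oxaziridine that gives 8S, −78 °C; AcOH quench
Reagents that add atoms: (camphorsulfonyl)oxaziridine, stereochemistry not shown (CC1(C)C2CCC13CS(=O)(=O)N4OC34C2)
Why: Kinetic deprotonation at the unhindered C8 methylene (not the ring methine C5) gives Z-enolate 20, which is hydroxylated by the N-sulfonyloxaziridine (Davis asymmetric enolate hydroxylation). The reagent is expected to control the C8 face by analogy with Z-enolates of aryl alkyl ketones; both enantiomers are available, and the one that delivers the 8S alcohol is chosen by trial.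

Step 12
Reactants: 21 (2S)-2-hydroxy-5-methyl-1-[(3aS,4R,7aR)-2,2,7-trimethyl-3a,4,5,7a-tetrahydro-1,3-benzodioxol-4-yl]hex-4-en-1-one
Product: 22 (2S)-5-methyl-2-[(triethylsilyl)oxy]-1-[(3aS,4R,7aR)-2,2,7-trimethyl-3a,4,5,7a-tetrahydro-1,3-benzodioxol-4-yl]hex-4-en-1-one
Conditions: Et3SiCl, imidazole, CH2Cl2, 0 °C
Reagents that add atoms: chlorotriethylsilane (CC[Si](Cl)(CC)CC)
Why: Silyl ether formation masks the hydroxyl for the titanium reagent; imidazole at 0 °C is too weak a base to epimerise C8 or C5.

Step 13
Reactants: 22 (2S)-5-methyl-2-[(triethylsilyl)oxy]-1-[(3aS,4R,7aR)-2,2,7-trimethyl-3a,4,5,7a-tetrahydro-1,3-benzodioxol-4-yl]hex-4-en-1-one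
Product: 23 triethyl({(3S)-6-methyl-2-[(3aS,4S,7aR)-2,2,7-trimethyl-3a,4,5,7a-tetrahydro-1,3-benzodioxol-4-yl]hepta-1,5-dien-3-yl}oxy)silane
Conditions: Cp2TiMe2, toluene, 65 °C, dark
Reagents that add atoms: dimethyltitanocene (C[Ti](C)(C1C=CC=C1)C1C=CC=C1)
Why: Petasis methylenation: the titanium methylidene formed by thermal loss of methane adds to the ketone and the oxatitanacycle fragments to the alkene. The reagent is non-basic, so the two α-centres and the β-oxygen survive where a phosphorus ylide would not.

Step 14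
Reactants: 23 triethyl({(3S)-6-methyl-2-[(3aS,4S,7aR)-2,2,7-trimethyl-3a,4,5,7a-tetrahydro-1,3-benzodioxol-4-yl]hepta-1,5-dien-3-yl}oxy)silane
Product: 24 (3S)-6-methyl-2-[(3aS,4S,7aR)-2,2,7-trimethyl-3a,4,5,7a-tetrahydro-1,3-benzodioxol-4-yl]hepta-1,5-dien-3-ol
Conditions: HF·pyridine, pyridine, THF, 0 °C
Reagents that add atoms: none
Why: Fluoride-driven cleavage of the triethylsilyl ether; the buffered reagent leaves the acetonide and the alkenes untouched.

Step 15
Reactants: 24 (3S)-6-methyl-2-[(3aS,4S,7aR)-2,2,7-trimethyl-3a,4,5,7a-tetrahydro-1,3-benzodioxol-4-yl]hepta-1,5-dien-3-ol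
Product: 25 (3S)-6-methyl-2-[(3aS,4S,7aR)-2,2,7-trimethyl-3a,4,5,7a-tetrahydro-1,3-benzodioxol-4-yl]hepta-1,5-dien-3-yl acetate
Conditions: Ac2O, pyridine, DMAP (cat.), CH2Cl2, 0 → 23 °C
Reagents that add atoms: acetic anhydride (CC(=O)OC(C)=O)
Why: Acylation of the secondary allylic alcohol installs the final C8 ester while both ring oxygens are still masked, so no deprotection is needed on the finished epoxy ketone.

Step 16
Reactants: 25 (3S)-6-methyl-2-[(3aS,4S,7aR)-2,2,7-trimethyl-3a,4,5,7a-tetrahydro-1,3-benzodioxol-4-yl]hepta-1,5-dien-3-yl acetate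
Product: 26 (3S)-2-[(1S,5R,6S)-5,6-dihydroxy-4-methylcyclohex-3-en-1-yl]-6-methylhepta-1,5-dien-3-yl acetate
Conditions: AcOH/H2O (4:1), 50 °C
Reagents that add atoms: none
Why: Acid-catalysed acetal hydrolysis; aqueous acetic acid is mild enough for the allylic acetate and the trisubstituted alkenes.

Step 17
Reactants: 26 (3S)-2-[(1S,5R,6S)-5,6-dihydroxy-4-methylcyclohex-3-en-1-yl]-6-methylhepta-1,5-dien-3-yl acetate
Product: 27 (3S)-2-[(1S,6S)-6-hydroxy-4-methyl-5-oxocyclohex-3-en-1-yl]-6-methylhepta-1,5-dien-3-yl acetate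
Conditions: MnO2 (activated, excess), CH2Cl2, 23 °C
Reagents that add atoms: none
Why: Chemoselective MnO2 oxidation of the allylic C1 carbinol leaves the C6 hydroxyl, which differentiates the two ring oxygens by oxidation level; the neutral medium should not enolise the α-ketol.

Step 18
Reactants: 27 (3S)-2-[(1S,6S)-6-hydroxy-4-methyl-5-oxocyclohex-3-en-1-yl]-6-methylhepta-1,5-dien-3-yl acetate; 28 angelic acid
Product: 30 (1S,6S)-6-[(3S)-3-(acetyloxy)-6-methylhepta-1,5-dien-2-yl]-3-methyl-2-oxocyclohex-3-en-1-yl (2Z)-2-methylbut-2-enoate, via mixed anhydride 29 (not isolated)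
Conditions: 28, 2,4,6-Cl3C6H2COCl, Et3N, toluene, 23 °C; then 27, 23 → 60 °C
Reagents that add atoms: none
Why: Yamaguchi-type mixed anhydride esterification: the alcohol attacks the unhindered angeloyl carbonyl of 29. Omitting a nucleophilic catalyst removes the usual addition–elimination path from Z to E.

Step 19
Reactants: 30 (1S,6S)-6-[(3S)-3-(acetyloxy)-6-methylhepta-1,5-dien-2-yl]-3-methyl-2-oxocyclohex-3-en-1-yl (2Z)-2-methylbut-2-enoate
Product: 31 (1S,2S,6S)-6-[(3S)-3-(acetyloxy)-6-methylhepta-1,5-dien-2-yl]-2-hydroxy-3-methylcyclohex-3-en-1-yl (2Z)-2-methylbut-2-enoate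
Conditions: NaBH4, CeCl3·7H2O, MeOH, −78 °C
Reagents that add atoms: none
Why: Luche 1,2-reduction: with the C5 chain and C6 ester both equatorial in the half-chair, axial hydride delivery should give the pseudo-equatorial C1 alcohol, trans to the ester and cis to the chain, as in the reduction of carvone to cis-carveol. The esters are inert, and the low temperature limits acyl migration.

Step 20
Reactants: 31 (1S,2S,6S)-6-[(3S)-3-(acetyloxy)-6-methylhepta-1,5-dien-2-yl]-2-hydroxy-3-methylcyclohex-3-en-1-yl (2Z)-2-methylbut-2-enoate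
Product: 32 (1R,2R,3S,4S,6S)-4-[(3S)-3-(acetyloxy)-6-methylhepta-1,5-dien-2-yl]-2-hydroxy-1-methyl-7-oxabicyclo[4.1.0]heptan-3-yl (2Z)-2-methylbut-2-enoate
Conditions: VO(acac)2 (cat.), tBuOOH, CH2Cl2, 0 → 23 °C
Reagents that add atoms: tert-butyl hydroperoxide (CC(C)(C)OO)
Why: Vanadium-catalysed hydroxyl-directed epoxidation: the peroxide bound to the vanadate ester of the C1 hydroxyl is delivered to the syn face of C2=C3, setting C2 and C3. The prenyl and methylene alkenes have no free allylic hydroxyl, and the angelate alkene is electron-poor.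

Step 21
Reactants: 32 (1R,2R,3S,4S,6S)-4-[(3S)-3-(acetyloxy)-6-methylhepta-1,5-dien-2-yl]-2-hydroxy-1-methyl-7-oxabicyclo[4.1.0]heptan-3-yl (2Z)-2-methylbut-2-enoate
Product: 33 (1S,3S,4S,6S)-4-[(3S)-3-(acetyloxy)-6-methylhepta-1,5-dien-2-yl]-1-methyl-2-oxo-7-oxabicyclo[4.1.0]heptan-3-yl (2Z)-2-methylbut-2-enoate
Conditions: Dess–Martin periodinane, NaHCO3, CH2Cl2, 0 → 23 °C
Reagents that add atoms: none
Why: Buffered Dess–Martin oxidation of the epoxy alcohol to the epoxy ketone; no stereocentre is touched, and the trans C5/C6 arrangement is the thermodynamically preferred one at the now enolisable C6.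

**Compound list**

1 | 2-deoxy-D-ribose | O=CC[C@H](O)[C@H](O)CO | starting material
2 | 2-deoxy-3,4-O-isopropylidene-D-erythro-pentopyranose (anomeric mixture) | OC1C[C@@H]2OC(C)(C)O[C@@H]2CO1 | intermediate
3 | 2-deoxy-3,4-O-isopropylidene-D-erythro-pentono-1,5-lactone | O=C1C[C@@H]2OC(C)(C)O[C@@H]2CO1 | intermediate
4 | methyl 2-[(4S,5R)-5-(hydroxymethyl)-2,2-dimethyl-1,3-dioxolan-4-yl]acetate | COC(=O)C[C@@H]1OC(C)(C)O[C@@H]1CO | intermediate
5 | methyl 2-[(4S,5S)-5-formyl-2,2-dimethyl-1,3-dioxolan-4-yl]acetate | COC(=O)C[C@@H]1OC(C)(C)O[C@@H]1C=O | intermediate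
6 | methylmagnesium bromide | C[Mg]Br | starting material
7 | methyl 2-[(4S,5R)-5-(1-hydroxyethyl)-2,2-dimethyl-1,3-dioxolan-4-yl]acetate (carbinol epimers) | COC(=O)C[C@@H]1OC(C)(C)O[C@@H]1C(C)O | intermediate
8 | methyl 2-[(4S,5S)-5-acetyl-2,2-dimethyl-1,3-dioxolan-4-yl]acetate | COC(=O)C[C@@H]1OC(C)(C)O[C@@H]1C(C)=O | intermediate
9 | vinylmagnesium bromide | C=C[Mg]Br | starting material
10 | bromomagnesium (2S)-2-[(4S,5S)-5-(2-methoxy-2-oxoethyl)-2,2-dimethyl-1,3-dioxolan-4-yl]but-3-en-2-olate | COC(=O)C[C@@H]1OC(C)(C)O[C@@H]1[C@](C)(C=C)O[Mg]Br | intermediate (not isolated)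
11 | (3aS,4S,7aS)-4-ethenyl-2,2,4-trimethyltetrahydro-4H-[1,3]dioxolo[4,5-c]pyran-6-one (cis-fused; vinyl on the face of the dioxolane oxygens) | O=C1C[C@@H]2OC(C)(C)O[C@@H]2[C@](C)(C=C)O1 | intermediate
12 | {[(3aS,4S,7aS)-4-ethenyl-2,2,4-trimethyl-3a,7a-dihydro-4H-[1,3]dioxolo[4,5-c]pyran-6-yl]oxy}trimethylsilane | C[Si](C)(C)OC1=C[C@@H]2OC(C)(C)O[C@@H]2[C@](C)(C=C)O1 | intermediate (not isolated)
13 | trimethylsilyl (3aS,4R,7aR)-2,2,7-trimethyl-3a,4,5,7a-tetrahydro-1,3-benzodioxole-4-carboxylate | C[Si](C)(C)OC(=O)[C@@H]1CC=C(C)[C@H]2OC(C)(C)O[C@H]21 | intermediate (not isolated)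
14 | (3aS,4R,7aR)-2,2,7-trimethyl-3a,4,5,7a-tetrahydro-1,3-benzodioxole-4-carboxylic acid (carboxyl trans to the adjacent ring oxygen) | OC(=O)[C@@H]1CC=C(C)[C@H]2OC(C)(C)O[C@H]21 | intermediate
15 | 1-{[(3aS,4R,7aR)-2,2,7-trimethyl-3a,4,5,7a-tetrahydro-1,3-benzodioxol-4-yl]carbonyl}-1H-imidazole | O=C([C@@H]1CC=C(C)[C@H]2OC(C)(C)O[C@H]21)n1ccnc1 | intermediate (not isolated)
16 | (3aS,4R,7aR)-N-methoxy-N,2,2,7-tetramethyl-3a,4,5,7a-tetrahydro-1,3-benzodioxole-4-carboxamide | CON(C)C(=O)[C@@H]1CC=C(C)[C@H]2OC(C)(C)O[C@H]21 | intermediate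
17 | 5-bromo-2-methylpent-2-ene | CC(C)=CCCBr | starting material
18 | (4-methylpent-3-en-1-yl)magnesium bromide | CC(C)=CCC[Mg]Br | intermediate (not isolated)
19 | 5-methyl-1-[(3aS,4R,7aR)-2,2,7-trimethyl-3a,4,5,7a-tetrahydro-1,3-benzodioxol-4-yl]hex-4-en-1-one | CC(C)=CCCC(=O)[C@@H]1CC=C(C)[C@H]2OC(C)(C)O[C@H]21 | intermediate
20 | potassium (1Z)-5-methyl-1-[(3aS,4R,7aR)-2,2,7-trimethyl-3a,4,5,7a-tetrahydro-1,3-benzodioxol-4-yl]hexa-1,4-dien-1-olate | CC(C)=CC/C=C(\[O-])[C@@H]1CC=C(C)[C@H]2OC(C)(C)O[C@H]21.[K+] | intermediate (not isolated)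
21 | (2S)-2-hydroxy-5-methyl-1-[(3aS,4R,7aR)-2,2,7-trimethyl-3a,4,5,7a-tetrahydro-1,3-benzodioxol-4-yl]hex-4-en-1-one | CC(C)=CC[C@H](O)C(=O)[C@@H]1CC=C(C)[C@H]2OC(C)(C)O[C@H]21 | intermediate
22 | (2S)-5-methyl-2-[(triethylsilyl)oxy]-1-[(3aS,4R,7aR)-2,2,7-trimethyl-3a,4,5,7a-tetrahydro-1,3-benzodioxol-4-yl]hex-4-en-1-one | CC(C)=CC[C@H](O[Si](CC)(CC)CC)C(=O)[C@@H]1CC=C(C)[C@H]2OC(C)(C)O[C@H]21 | intermediate
23 | triethyl({(3S)-6-methyl-2-[(3aS,4S,7aR)-2,2,7-trimethyl-3a,4,5,7a-tetrahydro-1,3-benzodioxol-4-yl]hepta-1,5-dien-3-yl}oxy)silane | CC(C)=CC[C@H](O[Si](CC)(CC)CC)C(=C)[C@@H]1CC=C(C)[C@H]2OC(C)(C)O[C@H]21 | intermediate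
24 | (3S)-6-methyl-2-[(3aS,4S,7aR)-2,2,7-trimethyl-3a,4,5,7a-tetrahydro-1,3-benzodioxol-4-yl]hepta-1,5-dien-3-ol | CC(C)=CC[C@H](O)C(=C)[C@@H]1CC=C(C)[C@H]2OC(C)(C)O[C@H]21 | intermediate
25 | (3S)-6-methyl-2-[(3aS,4S,7aR)-2,2,7-trimethyl-3a,4,5,7a-tetrahydro-1,3-benzodioxol-4-yl]hepta-1,5-dien-3-yl acetate | CC(C)=CC[C@H](OC(C)=O)C(=C)[C@@H]1CC=C(C)[C@H]2OC(C)(C)O[C@H]21 | intermediate
26 | (3S)-2-[(1S,5R,6S)-5,6-dihydroxy-4-methylcyclohex-3-en-1-yl]-6-methylhepta-1,5-dien-3-yl acetate (cis-diol, trans to the chain) | CC(C)=CC[C@H](OC(C)=O)C(=C)[C@@H]1CC=C(C)[C@@H](O)[C@H]1O | intermediate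
27 | (3S)-2-[(1S,6S)-6-hydroxy-4-methyl-5-oxocyclohex-3-en-1-yl]-6-methylhepta-1,5-dien-3-yl acetate | CC(C)=CC[C@H](OC(C)=O)C(=C)[C@@H]1CC=C(C)C(=O)[C@H]1O | intermediate
28 | angelic acid, (2Z)-2-methylbut-2-enoic acid | C/C=C(/C)C(=O)O | starting material
29 | (2Z)-2-methylbut-2-enoic 2,4,6-trichlorobenzoic anhydride | C/C=C(/C)C(=O)OC(=O)c1c(Cl)cc(Cl)cc1Cl | intermediate (not isolated)
30 | (1S,6S)-6-[(3S)-3-(acetyloxy)-6-methylhepta-1,5-dien-2-yl]-3-methyl-2-oxocyclohex-3-en-1-yl (2Z)-2-methylbut-2-enoate | CC(C)=CC[C@H](OC(C)=O)C(=C)[C@@H]1CC=C(C)C(=O)[C@H]1OC(=O)/C(C)=C\C | intermediate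
31 | (1S,2S,6S)-6-[(3S)-3-(acetyloxy)-6-methylhepta-1,5-dien-2-yl]-2-hydroxy-3-methylcyclohex-3-en-1-yl (2Z)-2-methylbut-2-enoate (hydroxyl trans to the ester, cis to the chain) | CC(C)=CC[C@H](OC(C)=O)C(=C)[C@@H]1CC=C(C)[C@H](O)[C@H]1OC(=O)/C(C)=C\C | intermediate
32 | (1R,2R,3S,4S,6S)-4-[(3S)-3-(acetyloxy)-6-methylhepta-1,5-dien-2-yl]-2-hydroxy-1-methyl-7-oxabicyclo[4.1.0]heptan-3-yl (2Z)-2-methylbut-2-enoate (epoxide syn to the hydroxyl) | CC(C)=CC[C@H](OC(C)=O)C(=C)[C@@H]1C[C@@H]2O[C@]2(C)[C@H](O)[C@H]1OC(=O)/C(C)=C\C | intermediate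
33 | (1S,3S,4S,6S)-4-[(3S)-3-(acetyloxy)-6-methylhepta-1,5-dien-2-yl]-1-methyl-2-oxo-7-oxabicyclo[4.1.0]heptan-3-yl (2Z)-2-methylbut-2-enoate (CNP0125636.1) | C=C([C@H](CC=C(C)C)OC(C)=O)[C@@H]1C[C@@H]2O[C@]2(C)C(=O)[C@H]1OC(=O)/C(C)=C\C | target

**Step count and least certain steps**

Total: 21 steps. Longest linear sequence: 21 steps (1 → 33); compounds 6, 9, 17 and 28 enter as purchased reagents.

Step 8 (key step). The most likely failure is expulsion of the C6 alkoxide from the lactone enolate before O-silylation, which would open the dioxolane. The second is that the ketene acetal decays by C-silylation or hydrolysis before the strained boat transition state is reached. The fallback gives up the lactone tether but keeps the C4–C5 bond and the ring. It sets out from keto ester 8.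
- Wittig methylenation (Ph3P=CH2, THF, 0 °C) would give methyl 2-[(4S,5R)-2,2-dimethyl-5-(prop-1-en-2-yl)-1,3-dioxolan-4-yl]acetate F1.
- Transesterification with allyl alcohol and Ti(OiPr)4 would give the prop-2-en-1-yl ester F2.
- An open-chain Ireland–Claisen rearrangement through an unstrained chair (same internal silyl quench) would give (2R)-2-[(4S,5R)-2,2-dimethyl-5-(prop-1-en-2-yl)-1,3-dioxolan-4-yl]pent-4-enoic acid F3.
- Ring-closing metathesis of F3 with the second-generation Grubbs catalyst would close C2=C3 and return to acid 14.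
- In this variant C5 would rest on acyclic induction from C6 only, so the epimers at C5 might have to be separated at 14.

Step 7. Chelation may be incomplete, because a dioxolane oxygen is a weak donor and THF competes for magnesium. This would erode facial selectivity at C2; enolisation of the ketone could also epimerise C1. The fallback reverses the order of the two additions so that the non-chelated (Felkin–Anh) preference gives the same C2 configuration. It sets out from aldehyde 5.
- Vinylmagnesium bromide at −78 °C would give methyl 2-[(4S,5R)-5-(1-hydroxyprop-2-en-1-yl)-2,2-dimethyl-1,3-dioxolan-4-yl]acetate F4.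
- Dess–Martin oxidation would give the vinyl ketone methyl 2-[(4S,5S)-2,2-dimethyl-5-(prop-2-enoyl)-1,3-dioxolan-4-yl]acetate F5.
- The non-chelating reagent MeTi(OiPr)3 would add to F5 to give methyl 2-[(4S,5S)-5-[(2S)-2-hydroxybut-3-en-2-yl]-2,2-dimethyl-1,3-dioxolan-4-yl]acetate F6.
- Catalytic NaH in THF would close F6 to lactone 11.

Step 11. Facial selectivity at C8 may be poor, because reagent control on a dialkyl ketone enolate is less secure than on aryl ketones and may be opposed by the C5 centre. Some enolisation toward C5, followed by β-elimination, is also possible. The fallback corrects C8 after the methylene is in place. It sets out from alcohol 24, which would then be accompanied by its C8 epimer, (3R)-6-methyl-2-[(3aS,4S,7aR)-2,2,7-trimethyl-3a,4,5,7a-tetrahydro-1,3-benzodioxol-4-yl]hepta-1,5-dien-3-ol F7.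
- Dess–Martin oxidation would convert both epimers into the dienone 6-methyl-2-[(3aS,4S,7aR)-2,2,7-trimethyl-3a,4,5,7a-tetrahydro-1,3-benzodioxol-4-yl]hepta-1,5-dien-3-one F8.
- Corey–Bakshi–Shibata reduction with the (R)-methyl oxazaborolidine and catecholborane, with the branched alkenyl group as the large substituent, would return to 24 as the 3S alcohol.

Step 18. The angeloyl group may isomerise from Z to E during acyl transfer, and the α-ketol may tautomerise through its enediol under amine base and heat. The fallback builds the Z alkene after a mild acylation. It sets out from hydroxy enone 27.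
- Carbodiimide coupling with 2-[bis(2,2,2-trifluoroethoxy)phosphoryl]propanoic acid at 0 °C would give (1S,6S)-6-[(3S)-3-(acetyloxy)-6-methylhepta-1,5-dien-2-yl]-3-methyl-2-oxocyclohex-3-en-1-yl 2-[bis(2,2,2-trifluoroethoxy)phosphoryl]propanoate F9.
- Still–Gennari olefination of F9 with acetaldehyde (KN(SiMe3)2, 18-crown-6, THF, −78 °C) would form the Z-trisubstituted alkene and return to angelate 30.

Step 19. Hydride may be delivered from the face of the C5 chain, if the conformer with axial substituents or cerium coordination to the ester takes over, and the ester may migrate from O6 to O1 in the basic medium. The fallback inverts C1 after the reduction. It sets out from enone 30.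
- The wrong-face reduction product would be (1S,2R,6S)-6-[(3S)-3-(acetyloxy)-6-methylhepta-1,5-dien-2-yl]-2-hydroxy-3-methylcyclohex-3-en-1-yl (2Z)-2-methylbut-2-enoate F10.
- Mitsunobu reaction with chloroacetic acid (PPh3, diisopropyl azodicarboxylate) would give the inverted ester (1S,2S,6S)-6-[(3S)-3-(acetyloxy)-6-methylhepta-1,5-dien-2-yl]-2-[(chloroacetyl)oxy]-3-methylcyclohex-3-en-1-yl (2Z)-2-methylbut-2-enoate F11.
- Thiourea and NaHCO3 in ethanol would remove the chloroacetyl group selectively, leaving the acetate and angelate, and return to alcohol 31.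

**Further compounds**

F1 | step 8 | methyl 2-[(4S,5R)-2,2-dimethyl-5-(prop-1-en-2-yl)-1,3-dioxolan-4-yl]acetate | COC(=O)C[C@@H]1OC(C)(C)O[C@@H]1C(C)=C
F2 | step 8 | prop-2-en-1-yl 2-[(4S,5R)-2,2-dimethyl-5-(prop-1-en-2-yl)-1,3-dioxolan-4-yl]acetate | C=CCOC(=O)C[C@@H]1OC(C)(C)O[C@@H]1C(C)=C
F3 | step 8 | (2R)-2-[(4S,5R)-2,2-dimethyl-5-(prop-1-en-2-yl)-1,3-dioxolan-4-yl]pent-4-enoic acid | OC(=O)[C@H](CC=C)[C@@H]1OC(C)(C)O[C@@H]1C(C)=C
F4 | step 7 | methyl 2-[(4S,5R)-5-(1-hydroxyprop-2-en-1-yl)-2,2-dimethyl-1,3-dioxolan-4-yl]acetate (carbinol epimers) | COC(=O)C[C@@H]1OC(C)(C)O[C@@H]1C(O)C=C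
F5 | step 7 | methyl 2-[(4S,5S)-2,2-dimethyl-5-(prop-2-enoyl)-1,3-dioxolan-4-yl]acetate | COC(=O)C[C@@H]1OC(C)(C)O[C@@H]1C(=O)C=C
F6 | step 7 | methyl 2-[(4S,5S)-5-[(2S)-2-hydroxybut-3-en-2-yl]-2,2-dimethyl-1,3-dioxolan-4-yl]acetate | COC(=O)C[C@@H]1OC(C)(C)O[C@@H]1[C@](C)(C=C)O
F7 | step 11 | (3R)-6-methyl-2-[(3aS,4S,7aR)-2,2,7-trimethyl-3a,4,5,7a-tetrahydro-1,3-benzodioxol-4-yl]hepta-1,5-dien-3-ol | CC(C)=CC[C@@H](O)C(=C)[C@@H]1CC=C(C)[C@H]2OC(C)(C)O[C@H]21
F8 | step 11 | 6-methyl-2-[(3aS,4S,7aR)-2,2,7-trimethyl-3a,4,5,7a-tetrahydro-1,3-benzodioxol-4-yl]hepta-1,5-dien-3-one | CC(C)=CCC(=O)C(=C)[C@@H]1CC=C(C)[C@H]2OC(C)(C)O[C@H]21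
F9 | step 18 | (1S,6S)-6-[(3S)-3-(acetyloxy)-6-methylhepta-1,5-dien-2-yl]-3-methyl-2-oxocyclohex-3-en-1-yl 2-[bis(2,2,2-trifluoroethoxy)phosphoryl]propanoate (epimers at the phosphonate carbon) | CC(C)=CC[C@H](OC(C)=O)C(=C)[C@@H]1CC=C(C)C(=O)[C@H]1OC(=O)C(C)P(=O)(OCC(F)(F)F)OCC(F)(F)F
F10 | step 19 | (1S,2R,6S)-6-[(3S)-3-(acetyloxy)-6-methylhepta-1,5-dien-2-yl]-2-hydroxy-3-methylcyclohex-3-en-1-yl (2Z)-2-methylbut-2-enoate | CC(C)=CC[C@H](OC(C)=O)C(=C)[C@@H]1CC=C(C)[C@@H](O)[C@H]1OC(=O)/C(C)=C\C
F11 | step 19 | (1S,2S,6S)-6-[(3S)-3-(acetyloxy)-6-methylhepta-1,5-dien-2-yl]-2-[(chloroacetyl)oxy]-3-methylcyclohex-3-en-1-yl (2Z)-2-methylbut-2-enoate | CC(C)=CC[C@H](OC(C)=O)C(=C)[C@@H]1CC=C(C)[C@H](OC(=O)CCl)[C@H]1OC(=O)/C(C)=C\C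
A1 | alternative 1 | (2S,3Z,6Z,8S)-8-{[tert-butyl(dimethyl)silyl]oxy}-2-[(4-methoxyphenyl)methoxy]-3,7,11-trimethyldodeca-3,6,10-trienal | O=C[C@@H](OCc1ccc(OC)cc1)/C(C)=C\C/C=C(/C)[C@H](CC=C(C)C)O[Si](C)(C)C(C)(C)C
A2 | alternative 1 | (1S,2S,6S)-6-[(3S)-3-{[tert-butyl(dimethyl)silyl]oxy}-6-methylhepta-1,5-dien-2-yl]-2-[(4-methoxyphenyl)methoxy]-3-methylcyclohex-3-en-1-ol | C=C([C@H](CC=C(C)C)O[Si](C)(C)C(C)(C)C)[C@@H]1CC=C(C)[C@H](OCc2ccc(OC)cc2)[C@H]1O
A3 | alternative 2 | (2S,3R)-2-{[tert-butyl(dimethyl)silyl]oxy}-3-(2-methyl-1,3-dioxolan-2-yl)cyclobutan-1-one | O=C1C[C@@H](C2(C)OCCO2)[C@@H]1O[Si](C)(C)C(C)(C)C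
A4 | alternative 2 | trimethyl(prop-1-yn-1-yl)silane | CC#C[Si](C)(C)C
A5 | alternative 2 | (5R,6S)-6-{[tert-butyl(dimethyl)silyl]oxy}-2-methyl-5-(2-methyl-1,3-dioxolan-2-yl)-3-(trimethylsilyl)cyclohex-2-en-1-one | CC1=C([Si](C)(C)C)C[C@@H](C2(C)OCCO2)[C@H](O[Si](C)(C)C(C)(C)C)C1=O
A6 | alternative 3 | (3S,4S,5S,7S)-7-{[tert-butyl(dimethyl)silyl]oxy}-4-[(4-methoxyphenyl)methoxy]-2,10-dimethyl-6-methylidene-5-(prop-2-en-1-yl)undeca-1,9-dien-3-ol | C=CC[C@H]([C@H](OCc1ccc(OC)cc1)[C@@H](O)C(C)=C)C(=C)[C@H](CC=C(C)C)O[Si](C)(C)C(C)(C)C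
A7 | alternative 3 | (1S,5S,6S)-5-[(3S)-3-{[tert-butyl(dimethyl)silyl]oxy}-6-methylhepta-1,5-dien-2-yl]-6-[(4-methoxyphenyl)methoxy]-2-methylcyclohex-2-en-1-ol | C=C([C@H](CC=C(C)C)O[Si](C)(C)C(C)(C)C)[C@@H]1CC=C(C)[C@H](O)[C@H]1OCc1ccc(OC)cc1
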